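**Plan**

1. Retrosynthesis: the butenolide bonds C2–C3 and C4–C5 (furan-2(5H)-one numbering) are cut together, giving a dienyne and a 5-alkoxyoxazole held by a temporary O–CH2–SiMe2 tether. Next cut is the C(sp)–C(sp2) bond of the dienyne (Sonogashira), then the alkylidene C=C (Still–Gennari) and the γ-lactone C–O; the chain is farnesol.
2. Forward order: farnesol → trisnor aldehyde 5 → (Z)-enoate 11 → reduction/lactonisation closes the alkylidene γ-lactone (13) → dienyl iodide 16 → coupling with oxazole alkyne 22 → thermal cycloaddition, nitrile extrusion and hydrolysis close the butenolide last.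
3. Enabling feature: in the furan-2(5H)-one ring the C2(=O)–O1–C5H2 edge is the C5(OR)–O1–C2(H) edge of a 5-alkoxyoxazole, one hydrolysis away (2-alkoxyfuran level). C3 carries only H, so silicon can sit there as a removable anchor while C4 carries the dienyl chain.
4. Stereochemistry: (5R) from CBS reduction of an enone; the Z-alkylidene from the Still–Gennari olefination; the two trisubstituted E-alkenes from farnesol; the E-disubstituted alkene from the Takai olefination. The butenolide step creates no stereocentre.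

Key step: step 15

Remark: commercial (2E,6E)-farnesol is taken as geometrically pure; the alanine stereocentre of 20 is lost on oxazole formation, so the racemate is used.

**Route**

Step 1
Reactants: 1 (2E,6E)-farnesol
Product: 2 tert-butyl(diphenyl){[(2E,6E)-3,7,11-trimethyldodeca-2,6,10-trien-1-yl]oxy}silane
Conditions: TBDPSCl, imidazole, CH2Cl2, 0 °C to rt
Reagents that add atoms: tert-butyl(chloro)diphenylsilane, CC(C)(C)[Si](Cl)(c1ccccc1)c1ccccc1
Why: Imidazole-promoted silylation of the primary allylic alcohol; the acid-stable TBDPS ether should survive the periodic acid cleavage in step 3.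

Step 2
Reactants: 2 tert-butyl(diphenyl){[(2E,6E)-3,7,11-trimethyldodeca-2,6,10-trien-1-yl]oxy}silane
Product: 4 tert-butyl{[(2E,6E)-9-(3,3-dimethyloxiran-2-yl)-3,7-dimethylnona-2,6-dien-1-yl]oxy}diphenylsilane (racemic), via bromohydrin 3 (not isolated)
Conditions: NBS, THF–H2O, 0 °C; then K2CO3, MeOH, rt
Reagents that add atoms: water, O
Why: van Tamelen terminal functionalisation: the bromonium ion forms at the most accessible, electron-rich terminal alkene, water opens it at the tertiary carbon, and base closes the epoxide; the new stereocentre is racemic and is destroyed in step 3.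

Step 3
Reactants: 4 tert-butyl{[(2E,6E)-9-(3,3-dimethyloxiran-2-yl)-3,7-dimethylnona-2,6-dien-1-yl]oxy}diphenylsilane
Product: 5 (4E,8E)-10-[(tert-butyldiphenylsilyl)oxy]-4,8-dimethyldeca-4,8-dienal
Conditions: H5IO6, THF–Et2O, 0 °C
Reagents that add atoms: none
Why: Periodic acid hydrates the epoxide and cleaves the resulting glycol (Malaprade cleavage) to the trisnor aldehyde and acetone, leaving the trisubstituted alkenes and the silyl ether untouched.

Step 4
Reactants: 6 2-chloro-N-methoxy-N-methylacetamide; 7 2-methylprop-1-en-1-ylmagnesium bromide (Me2C=CHMgBr)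
Product: 8 1-chloro-4-methylpent-3-en-2-one
Conditions: THF, −78 to 0 °C; cold 1 M HCl quench
Reagents that add atoms: none
Why: Weinreb ketone synthesis: the chelated tetrahedral intermediate prevents over-addition and the C–Cl bond is not attacked at low temperature.

Step 5
Reactants: 9 methyl 2-[bis(2,2,2-trifluoroethoxy)phosphoryl]acetate; 8 1-chloro-4-methylpent-3-en-2-one
Product: 10 methyl 2-[bis(2,2,2-trifluoroethoxy)phosphoryl]-6-methyl-4-oxohept-5-enoate (racemic)
Conditions: NaH, THF, 0 °C (9 in excess); then 8, NaI (cat.), 0 °C to rt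
Reagents that add atoms: none
Why: SN2 C-alkylation of the stabilised phosphonoacetate anion by an α-chloroketone under iodide catalysis; excess 9 should suppress dialkylation.

Step 6
Reactants: 5 (4E,8E)-10-[(tert-butyldiphenylsilyl)oxy]-4,8-dimethyldeca-4,8-dienal; 10 methyl 2-[bis(2,2,2-trifluoroethoxy)phosphoryl]-6-methyl-4-oxohept-5-enoate
Product: 11 methyl (2Z,6E,10E)-12-[(tert-butyldiphenylsilyl)oxy]-6,10-dimethyl-2-(4-methyl-2-oxopent-3-en-1-yl)dodeca-2,6,10-trienoate
Conditions: KN(SiMe3)2, 18-crown-6, THF, −78 °C; then 5; NH4Cl quench at −78 °C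
Reagents that add atoms: none
Why: Still–Gennari olefination: the electron-poor phosphonate with a dissociated potassium counter-ion eliminates under kinetic control and places the ester cis to the chain (Z); only the CH flanked by P and CO2Me is deprotonated, and the cold quench should prevent migration of the new double bond toward the ketone.

Step 7
Reactants: 11 methyl (2Z,6E,10E)-12-[(tert-butyldiphenylsilyl)oxy]-6,10-dimethyl-2-(4-methyl-2-oxopent-3-en-1-yl)dodeca-2,6,10-trienoate
Product: 13 (3Z,5R)-3-{(4E,8E)-10-[(tert-butyldiphenylsilyl)oxy]-4,8-dimethyldeca-4,8-dien-1-ylidene}-5-(2-methylprop-1-en-1-yl)oxolan-2-one, via hydroxy ester 12 (not isolated)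
Conditions: (S)-2-methyl-CBS-oxazaborolidine (0.2 equiv), catecholborane, toluene, −78 °C; then PPTS (cat.), CH2Cl2, rt
Reagents that add atoms: none
Why: Corey–Bakshi–Shibata reduction: with the alkenyl group as the large and the CH2 group as the small substituent, the (S)-catalyst should give the (R)-allylic alcohol (catecholborane spares the alkenes and the enoate at −78 °C), and the γ-hydroxy ester then lactonises under mild acid without changing the alkylidene geometry.

Step 8
Reactants: 13 (3Z,5R)-3-{(4E,8E)-10-[(tert-butyldiphenylsilyl)oxy]-4,8-dimethyldeca-4,8-dien-1-ylidene}-5-(2-methylprop-1-en-1-yl)oxolan-2-one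
Product: 14 (3Z,5R)-3-[(4E,8E)-10-hydroxy-4,8-dimethyldeca-4,8-dien-1-ylidene]-5-(2-methylprop-1-en-1-yl)oxolan-2-one
Conditions: Bu4NF, AcOH, THF, 0 °C to rt
Reagents that add atoms: none
Why: Fluoride-driven desilylation; the acetic acid buffer should keep the lactone and the Z-alkylidene unit from base-induced opening or isomerisation.

Step 9
Reactants: 14 (3Z,5R)-3-[(4E,8E)-10-hydroxy-4,8-dimethyldeca-4,8-dien-1-ylidene]-5-(2-methylprop-1-en-1-yl)oxolan-2-one
Product: 15 (2E,6E,10Z)-3,7-dimethyl-10-[(5R)-5-(2-methylprop-1-en-1-yl)-2-oxooxolan-3-ylidene]deca-2,6-dienal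
Conditions: MnO2, CH2Cl2, rt
Reagents that add atoms: none
Why: Chemoselective MnO2 oxidation of the allylic alcohol to the enal with the 2E geometry retained.

Step 10
Reactants: 15 (2E,6E,10Z)-3,7-dimethyl-10-[(5R)-5-(2-methylprop-1-en-1-yl)-2-oxooxolan-3-ylidene]deca-2,6-dienal
Product: 16 (3Z,5R)-3-[(4E,8E,10E)-11-iodo-4,8-dimethylundeca-4,8,10-trien-1-ylidene]-5-(2-methylprop-1-en-1-yl)oxolan-2-one
Conditions: CrCl2, CHI3, THF–dioxane, 0 °C to rt, dark
Reagents that add atoms: iodoform, IC(I)I
Why: Takai olefination: the geminal dichromium species from iodoform adds to the aldehyde and eliminates to the (E)-vinyl iodide; lactones and enoates are inert to CrCl2.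

Step 11
Reactants: 17 ethynylmagnesium bromide (HC≡CMgBr); 18 chloro(chloromethyl)dimethylsilane
Product: 19 (chloromethyl)(ethynyl)dimethylsilane
Conditions: THF, 0 °C to rt
Reagents that add atoms: none
Why: Grignard substitution at silicon; the Si–Cl bond is far more electrophilic than the C–Cl bond.

Step 12
Reactants: 20 N-formyl-DL-alanine; 19 (chloromethyl)(ethynyl)dimethylsilane
Product: 21 [ethynyl(dimethyl)silyl]methyl N-formyl-DL-alaninate
Conditions: Cs2CO3 (0.55 equiv), DMF, rt; then 19, NaI (cat.), 60 °C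
Reagents that add atoms: none
Why: SN2 O-alkylation of the caesium carboxylate by the α-silyl alkyl chloride under iodide catalysis, the usual route to silylmethyl esters.

Step 13
Reactants: 21 [ethynyl(dimethyl)silyl]methyl N-formyl-DL-alaninate
Product: 22 5-{[ethynyl(dimethyl)silyl]methoxy}-4-methyl-1,3-oxazole
Conditions: P2O5, CHCl3, reflux; cold aq K2CO3 work-up
Reagents that add atoms: none
Why: Robinson–Gabriel-type cyclodehydration of an N-formyl α-amino ester (ester oxygen attacks the activated formamide), the classical route to 5-alkoxy-4-methyloxazoles; the anhydrous medium should leave the alkynylsilane intact.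

Step 14
Reactants: 16 (3Z,5R)-3-[(4E,8E,10E)-11-iodo-4,8-dimethylundeca-4,8,10-trien-1-ylidene]-5-(2-methylprop-1-en-1-yl)oxolan-2-one; 22 5-{[ethynyl(dimethyl)silyl]methoxy}-4-methyl-1,3-oxazole
Product: 23 (3Z,5R)-3-{(4E,8E,10E)-13-[dimethyl({[(4-methyl-1,3-oxazol-5-yl)oxy]methyl})silyl]-4,8-dimethyltrideca-4,8,10-trien-12-yn-1-ylidene}-5-(2-methylprop-1-en-1-yl)oxolan-2-one
Conditions: Pd(PPh3)4 (cat.), CuI (cat.), Et3N, THF, rt, dark
Reagents that add atoms: none
Why: Sonogashira coupling of an ethynylsilane (as with trimethylsilylacetylene) with retention of the E-vinyl geometry; the amine base is too weak to open the oxazole or enolise the lactone.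

Step 15
Reactants: 23 (3Z,5R)-3-{(4E,8E,10E)-13-[dimethyl({[(4-methyl-1,3-oxazol-5-yl)oxy]methyl})silyl]-4,8-dimethyltrideca-4,8,10-trien-12-yn-1-ylidene}-5-(2-methylprop-1-en-1-yl)oxolan-2-one
Product: 26 (3Z,5R)-3-[(4E,8E,10E)-4,8-dimethyl-11-(5-oxo-2,5-dihydrofuran-3-yl)undeca-4,8,10-trien-1-ylidene]-5-(2-methylprop-1-en-1-yl)oxolan-2-one, via oxa-bridged cycloadduct 24 (not isolated), via fused silylalkoxyfuran 25 (not isolated)
Conditions: toluene (0.005 M, degassed), BHT (cat.), 130 °C, sealed tube; then THF–0.1 M aq HCl, 0 °C to rt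
Reagents that add atoms: water, O
Why: Proposed new method: on heating, the electron-rich 5-alkoxy-4-methyloxazole acts as a 2-azadiene (C2=N3–C4=C5) toward the silicon-bound, diene-conjugated alkyne in an intramolecular normal-demand [4+2] cycloaddition that joins oxazole C5 to the silyl-bearing alkyne carbon and oxazole C2 to the chain-bearing alkyne carbon; the oxa-bridged adduct 24 then loses acetonitrile by [4+2] cycloreversion to the fused 2-alkoxy-3-silylfuran 25, which dilute acid should protodesilylate at the ketene-acetal carbon (ipso protonation gives a cation stabilised by two oxygens and by the β-silicon) and hydrolyse to the conjugated butenolide, releasing the tether as (hydroxymethyl)dimethylsilanol. The closest known reaction type is the intramolecular oxazole–alkyne Diels–Alder/retro-Diels–Alder synthesis of 2-alkoxyfurans and their hydrolysis to butenolides, where the tether is carbon-based, attached to oxazole C2 and retained; the new element is a traceless O–CH2–SiMe2 tether from the oxazole 5-oxygen to the alkyne terminus. Ring closure: the temporary five-membered 1,3-oxasilole ring forms in the fused mode (tether on the diene terminus, three linking atoms), and the butenolide ring arises by extrusion of the C4–N3 unit as a nitrile from the bicyclo[2.2.1] adduct. No stereocentre is created in the product: the two bridgehead centres of 24 are transient (both become sp2), and the (5R) centre and all alkene geometries lie outside the reacting atoms. The selectivity needed is regiochemical (the future butenolide CH must bond to the alkoxy-bearing oxazole carbon, which an untethered alkoxyoxazole would not be expected to deliver with a conjugated alkyne) and is enforced by the short tether, which can only span oxazole C5 and the silicon-bearing alkyne carbon; the alkyne is also the only π-bond the tether can reach, so the other alkenes and the alkylidene lactone should be spectators.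

**Compound list**

1 | (2E,6E)-farnesol | CC(C)=CCC/C(C)=C/CC/C(C)=C/CO | starting material
2 | tert-butyl(diphenyl){[(2E,6E)-3,7,11-trimethyldodeca-2,6,10-trien-1-yl]oxy}silane | CC(C)=CCC/C(C)=C/CC/C(C)=C/CO[Si](c1ccccc1)(c1ccccc1)C(C)(C)C | intermediate
3 | (6E,10E)-3-bromo-12-[(tert-butyldiphenylsilyl)oxy]-2,6,10-trimethyldodeca-6,10-dien-2-ol (racemic bromohydrin) | CC(C)(O)C(Br)CC/C(C)=C/CC/C(C)=C/CO[Si](c1ccccc1)(c1ccccc1)C(C)(C)C | intermediate
4 | tert-butyl{[(2E,6E)-9-(3,3-dimethyloxiran-2-yl)-3,7-dimethylnona-2,6-dien-1-yl]oxy}diphenylsilane (racemic) | CC1(C)OC1CC/C(C)=C/CC/C(C)=C/CO[Si](c1ccccc1)(c1ccccc1)C(C)(C)C | intermediate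
5 | (4E,8E)-10-[(tert-butyldiphenylsilyl)oxy]-4,8-dimethyldeca-4,8-dienal | O=CCC/C(C)=C/CC/C(C)=C/CO[Si](c1ccccc1)(c1ccccc1)C(C)(C)C | intermediate
6 | 2-chloro-N-methoxy-N-methylacetamide | CON(C)C(=O)CCl | starting material
7 | 2-methylprop-1-en-1-ylmagnesium bromide | CC(C)=C[Mg]Br | starting material
8 | 1-chloro-4-methylpent-3-en-2-one | CC(C)=CC(=O)CCl | intermediate
9 | methyl 2-[bis(2,2,2-trifluoroethoxy)phosphoryl]acetate | COC(=O)CP(=O)(OCC(F)(F)F)OCC(F)(F)F | starting material
10 | methyl 2-[bis(2,2,2-trifluoroethoxy)phosphoryl]-6-methyl-4-oxohept-5-enoate (racemic) | COC(=O)C(CC(=O)C=C(C)C)P(=O)(OCC(F)(F)F)OCC(F)(F)F | intermediate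
11 | methyl (2Z,6E,10E)-12-[(tert-butyldiphenylsilyl)oxy]-6,10-dimethyl-2-(4-methyl-2-oxopent-3-en-1-yl)dodeca-2,6,10-trienoate | COC(=O)/C(CC(=O)C=C(C)C)=C\CC/C(C)=C/CC/C(C)=C/CO[Si](c1ccccc1)(c1ccccc1)C(C)(C)C | intermediate
12 | methyl (2Z,6E,10E)-12-[(tert-butyldiphenylsilyl)oxy]-2-[(2R)-2-hydroxy-4-methylpent-3-en-1-yl]-6,10-dimethyldodeca-2,6,10-trienoate | COC(=O)/C(C[C@@H](O)C=C(C)C)=C\CC/C(C)=C/CC/C(C)=C/CO[Si](c1ccccc1)(c1ccccc1)C(C)(C)C | intermediate
13 | (3Z,5R)-3-{(4E,8E)-10-[(tert-butyldiphenylsilyl)oxy]-4,8-dimethyldeca-4,8-dien-1-ylidene}-5-(2-methylprop-1-en-1-yl)oxolan-2-one | CC(C)=C[C@H]1C/C(=C/CC/C(C)=C/CC/C(C)=C/CO[Si](c2ccccc2)(c2ccccc2)C(C)(C)C)C(=O)O1 | intermediate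
14 | (3Z,5R)-3-[(4E,8E)-10-hydroxy-4,8-dimethyldeca-4,8-dien-1-ylidene]-5-(2-methylprop-1-en-1-yl)oxolan-2-one | CC(C)=C[C@H]1C/C(=C/CC/C(C)=C/CC/C(C)=C/CO)C(=O)O1 | intermediate
15 | (2E,6E,10Z)-3,7-dimethyl-10-[(5R)-5-(2-methylprop-1-en-1-yl)-2-oxooxolan-3-ylidene]deca-2,6-dienal | CC(C)=C[C@H]1C/C(=C/CC/C(C)=C/CC/C(C)=C/C=O)C(=O)O1 | intermediate
16 | (3Z,5R)-3-[(4E,8E,10E)-11-iodo-4,8-dimethylundeca-4,8,10-trien-1-ylidene]-5-(2-methylprop-1-en-1-yl)oxolan-2-one | CC(C)=C[C@H]1C/C(=C/CC/C(C)=C/CC/C(C)=C/C=C/I)C(=O)O1 | intermediate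
17 | ethynylmagnesium bromide | C#C[Mg]Br | starting material
18 | chloro(chloromethyl)dimethylsilane | C[Si](C)(Cl)CCl | starting material
19 | (chloromethyl)(ethynyl)dimethylsilane | C#C[Si](C)(C)CCl | intermediate
20 | N-formyl-DL-alanine | CC(NC=O)C(=O)O | starting material
21 | [ethynyl(dimethyl)silyl]methyl N-formyl-DL-alaninate | CC(NC=O)C(=O)OC[Si](C)(C)C#C | intermediate
22 | 5-{[ethynyl(dimethyl)silyl]methoxy}-4-methyl-1,3-oxazole | Cc1ncoc1OC[Si](C)(C)C#C | intermediate
23 | (3Z,5R)-3-{(4E,8E,10E)-13-[dimethyl({[(4-methyl-1,3-oxazol-5-yl)oxy]methyl})silyl]-4,8-dimethyltrideca-4,8,10-trien-12-yn-1-ylidene}-5-(2-methylprop-1-en-1-yl)oxolan-2-one | CC(C)=C[C@H]1C/C(=C/CC/C(C)=C/CC/C(C)=C/C=C/C#C[Si](C)(C)COc2ocnc2C)C(=O)O1 | intermediate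
24 | 7-oxa-2-azabicyclo[2.2.1]hepta-2,5-diene cycloadduct: oxazole C5 bonded to the silyl-bearing alkyne carbon, oxazole C2 to the chain-bearing alkyne carbon, O–CH2–SiMe2 bridge from the C5 bridgehead to the adjacent alkene carbon (two bridgehead diastereomers, undefined) | CC(C)=C[C@H]1C/C(=C/CC/C(C)=C/CC/C(C)=C/C=C/C2=C3[Si](C)(C)COC34OC2N=C4C)C(=O)O1 | intermediate
25 | fused 2-alkoxy-3-silylfuran: furan whose C2 and C3 are bridged by O–CH2–SiMe2 (furo-fused 1,3-oxasilole), trienyl lactone chain on furan C4, H on furan C5 | CC(C)=C[C@H]1C/C(=C/CC/C(C)=C/CC/C(C)=C/C=C/c2coc3OC[Si](C)(C)c23)C(=O)O1 | intermediate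
26 | (3Z,5R)-3-[(4E,8E,10E)-4,8-dimethyl-11-(5-oxo-2,5-dihydrofuran-3-yl)undeca-4,8,10-trien-1-ylidene]-5-(2-methylprop-1-en-1-yl)oxolan-2-one | CC(C)=C[C@H]1C/C(=C/CC/C(C)=C/CC/C(C)=C/C=C/C2=CC(=O)OC2)C(=O)O1 | target

**Step count and risks**

Total steps: 15. Longest linear sequence: 10 steps (1, 2, 3, 6, 7, 8, 9, 10, 14, 15).

1. Step 15 (bears the label "Proposed new method:"). The cycloaddition may be too slow to outrun thermal oligomerisation of the dienyne. In the hydrolysis, protonation of the alkoxyfuran at its 5-position instead of at the silicon-bearing carbon would leave silicon on the butenolide. Fallback with known chemistry, setting out from dienyl iodide 16 and returning at target 26: Stille coupling of 16 with 4-(tributylstannyl)furan-2(5H)-one F1 (from commercial 4-bromofuran-2(5H)-one and (Bu3Sn)2 with Pd(PPh3)4 in toluene at 80 °C) under Pd2(dba)3, AsPh3 and CuI in DMF at rt should give 26 directly; it forms the bond between butenolide C4 and the diene instead of the two ring bonds.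

2. Step 6. The bulky α-substituent may erode the Z-selectivity, and base may move the new double bond into conjugation with the ketone. Fallback, setting out from aldehyde 5 (with chloroketone 8 of the route) and returning at lactone 13, fixes the geometry by anti-addition to an alkyne instead of by olefination. Ohira–Bestmann homologation of 5 (dimethyl (1-diazo-2-oxopropyl)phosphonate, K2CO3, MeOH) should give the terminal alkyne F2. In parallel, CBS reduction of 8 with the (S)-oxazaborolidine and catecholborane should give (2S)-1-chloro-4-methylpent-3-en-2-ol F3, closed with NaOH to (2S)-2-(2-methylprop-1-en-1-yl)oxirane F4. The lithium acetylide of F2 (n-BuLi, THF–DMSO) should open F4 at its CH2 carbon to the (4R)-homopropargylic alcohol F5. Hydroxyl-directed trans-hydrostannation ([Cp*RuCl]4, Bu3SnH, CH2Cl2) should place tin on the proximal alkyne carbon cis to the chain, giving alkenylstannane F6. Iododestannylation (I2, CH2Cl2, 0 °C) gives the (Z)-vinyl iodide F7, and carbonylative lactonisation (PdCl2(PPh3)2, CO 1 atm, K2CO3, THF, 50 °C) with retention returns 13.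

3. Step 10. E-selectivity may be incomplete with the enal, and the light-sensitive dienyl iodide may be lost during the reaction and isolation. Fallback, setting out from enal 15 and returning at iodide 16: Ohira–Bestmann homologation (dimethyl (1-diazo-2-oxopropyl)phosphonate, K2CO3, MeOH, 0 °C) should give the terminal enyne F8; hydrozirconation with Cp2Zr(H)Cl in THF at 0 °C followed by I2 returns 16 with the E-geometry fixed by syn-addition.

**Further compounds**

F1 | step 15 | 4-(tributylstannyl)furan-2(5H)-one | CCCC[Sn](CCCC)(CCCC)C1=CC(=O)OC1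
F2 | step 6 | tert-butyl{[(2E,6E)-3,7-dimethylundeca-2,6-dien-10-yn-1-yl]oxy}diphenylsilane | C#CCC/C(C)=C/CC/C(C)=C/CO[Si](c1ccccc1)(c1ccccc1)C(C)(C)C
F3 | step 6 | (2S)-1-chloro-4-methylpent-3-en-2-ol | CC(C)=C[C@H](O)CCl
F4 | step 6 | (2S)-2-(2-methylprop-1-en-1-yl)oxirane | CC(C)=C[C@H]1CO1
F5 | step 6 | (4R,10E,14E)-16-[(tert-butyldiphenylsilyl)oxy]-2,10,14-trimethylhexadeca-2,10,14-trien-6-yn-4-ol | CC(C)=C[C@H](O)CC#CCC/C(C)=C/CC/C(C)=C/CO[Si](c1ccccc1)(c1ccccc1)C(C)(C)C
F6 | step 6 | (4R,6Z,10E,14E)-16-[(tert-butyldiphenylsilyl)oxy]-2,10,14-trimethyl-6-(tributylstannyl)hexadeca-2,6,10,14-tetraen-4-ol | CC(C)=C[C@H](O)C/C(=C/CC/C(C)=C/CC/C(C)=C/CO[Si](c1ccccc1)(c1ccccc1)C(C)(C)C)[Sn](CCCC)(CCCC)CCCC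
F7 | step 6 | (4R,6Z,10E,14E)-16-[(tert-butyldiphenylsilyl)oxy]-6-iodo-2,10,14-trimethylhexadeca-2,6,10,14-tetraen-4-ol | CC(C)=C[C@H](O)C/C(I)=C/CC/C(C)=C/CC/C(C)=C/CO[Si](c1ccccc1)(c1ccccc1)C(C)(C)C
F8 | step 10 | (3Z,5R)-3-[(4E,8E)-4,8-dimethylundeca-4,8-dien-10-yn-1-ylidene]-5-(2-methylprop-1-en-1-yl)oxolan-2-one | CC(C)=C[C@H]1C/C(=C/CC/C(C)=C/CC/C(C)=C/C#C)C(=O)O1
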